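**Strategy.** The route rests on cutting the ring A C4–O bond. The free carboxyl on the enol-ether α-carbon is tied through the ether oxygen to ring A C3 and is made to oxygenate the neighbouring C4–H. One palladium-catalysed operation cleaves that C–H bond and closes the six-membered 1,4-benzodioxin-2-one lactone (carboxyl O–C(=O)–Cα–O–C3–C4), so ring A enters as plain 3-iodophenol. The precursor is the fully assembled (Z)-α-aryloxyacrylic acid carrying the ring A cinnamate of acetonide-protected tert-butyl (R)-danshensu. It is built by O–H insertion, Horner–Wadsworth–Emmons olefination and a Heck coupling. Acid deprotection and mild lactone hydrolysis then release the 4-phenol and the acid together.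

Key step: step 11

Assumption: (R)-danshensu is used as the free acid (the commercial sodium salt is acidified first); 3-iodophenol, acryloyl chloride and ethyl 2-diazo-2-(diethoxyphosphoryl)acetate are bought.

**Step 1**
Reactants: 1 2,2-dimethyl-1,3-benzodioxole
Product: 2 5-bromo-2,2-dimethyl-1,3-benzodioxole
Conditions: NBS (1.05 equiv), DMF, 0 °C → rt, dark
Reagents that add atoms: N-bromosuccinimide, O=C1CCC(=O)N1Br
Why: Electrophilic aromatic bromination occurs para to a ring oxygen, at C5, because the positions next to the ketal oxygens are hindered and the neutral conditions spare the ketal.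

**Step 2**
Reactants: 2 5-bromo-2,2-dimethyl-1,3-benzodioxole
Product: 4 2,2-dimethyl-1,3-benzodioxole-5-carbaldehyde, via aryllithium 3 (not isolated)
Conditions: n-BuLi (1.05 equiv), THF, −78 °C; DMF, −78 °C → 0 °C; aq. NH4Cl
Reagents that add atoms: N,N-dimethylformamide, CN(C)C=O
Why: Bromine–lithium exchange followed by formylation of the aryllithium with DMF (Bouveault-type aldehyde synthesis) is fast at low temperature and leaves the base-stable ketal untouched.

**Step 3**
Reactants: 5 (R)-danshensu
Product: 6 (5R)-5-[(2,2-dimethyl-1,3-benzodioxol-5-yl)methyl]-2,2-dimethyl-1,3-dioxolan-4-one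
Conditions: 2,2-dimethoxypropane (excess), TsOH·H2O (5 mol%), acetone/toluene, reflux with MeOH removal over 4 Å sieves; Et3N quench
Reagents that add atoms: 2,2-dimethoxypropane, COC(C)(C)OC
Why: Acid-catalysed transketalisation should close the α-hydroxy acid to the dioxolanone and the catechol to the benzodioxole in one operation, and the R centre is retained because no bond to it is broken and nothing enolises under acid.

**Step 4**
Reactants: 6 (5R)-5-[(2,2-dimethyl-1,3-benzodioxol-5-yl)methyl]-2,2-dimethyl-1,3-dioxolan-4-one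
Product: 7 (2R)-3-(2,2-dimethyl-1,3-benzodioxol-5-yl)-2-hydroxypropanoic acid
Conditions: LiOH (2 equiv), THF/H2O, 0 °C; cold 1 M HCl to pH 3
Reagents that add atoms: water (delivered as LiOH/H2O), O
Why: Saponification of the activated dioxolanone is fast at 0 °C, the catechol ketal is inert to base, and the α-hydroxy carboxylate formed does not racemise.

**Step 5**
Reactants: 7 (2R)-3-(2,2-dimethyl-1,3-benzodioxol-5-yl)-2-hydroxypropanoic acid
Product: 8 tert-butyl (2R)-3-(2,2-dimethyl-1,3-benzodioxol-5-yl)-2-hydroxypropanoate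
Conditions: tert-butyl 2,2,2-trichloroacetimidate (2 equiv), CH2Cl2/cyclohexane, rt
Reagents that add atoms: tert-butyl 2,2,2-trichloroacetimidate, CC(C)(C)OC(=N)C(Cl)(Cl)Cl
Why: In this imidate esterification the acid itself activates the reagent, so without added Lewis acid only the carboxyl is tert-butylated and the secondary alcohol and the ketal stay free and intact.

**Step 6**
Reactants: 8 tert-butyl (2R)-3-(2,2-dimethyl-1,3-benzodioxol-5-yl)-2-hydroxypropanoate; 9 acryloyl chloride
Product: 10 tert-butyl (2R)-2-(acryloyloxy)-3-(2,2-dimethyl-1,3-benzodioxol-5-yl)propanoate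
Conditions: Et3N (1.5 equiv), CH2Cl2, −20 °C → 0 °C
Reagents that add atoms: none
Why: O-acylation of the secondary alcohol with an acid chloride proceeds at the oxygen only, so the configuration at C2 is untouched.

**Step 7**
Reactants: 11 3-iodophenol; 12 ethyl 2-diazo-2-(diethoxyphosphoryl)acetate
Product: 13 ethyl 2-(diethoxyphosphoryl)-2-(3-iodophenoxy)acetate (racemic)
Conditions: Rh2(OAc)4 (2 mol%), toluene, 80 °C, slow addition of 12
Reagents that add atoms: none
Why: Rhodium-carbenoid O–H insertion, in which the phenol oxygen captures the electrophilic carbenoid and a proton shift follows, is an established way to α-aryloxy phosphonoacetates; the new carbon is racemic and becomes an alkene carbon in step 8.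

**Step 8**
Reactants: 13 ethyl 2-(diethoxyphosphoryl)-2-(3-iodophenoxy)acetate; 4 2,2-dimethyl-1,3-benzodioxole-5-carbaldehyde
Product: 14 ethyl (2Z)-3-(2,2-dimethyl-1,3-benzodioxol-5-yl)-2-(3-iodophenoxy)prop-2-enoate
Conditions: LiCl (1.2 equiv), DBU (1.1 equiv), MeCN, 0 °C → rt; chromatography
Reagents that add atoms: none
Why: Horner–Wadsworth–Emmons olefination under mild lithium chloride/amine conditions is reversible in the addition step and should favour the alkene with the ester trans to ring B, which is the Z isomer; any E isomer is removed here.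

**Step 9**
Reactants: 14 ethyl (2Z)-3-(2,2-dimethyl-1,3-benzodioxol-5-yl)-2-(3-iodophenoxy)prop-2-enoate
Product: 15 (2Z)-3-(2,2-dimethyl-1,3-benzodioxol-5-yl)-2-(3-iodophenoxy)prop-2-enoic acid
Conditions: LiOH·H2O (3 equiv), THF/MeOH/H2O, rt → 40 °C; cold 1 M HCl to pH 3
Reagents that add atoms: water (delivered as LiOH/H2O), O
Why: Saponification is done while this is the only ester in the molecule, and the ketal, the aryl iodide and the trisubstituted Z alkene are inert to hydroxide.

**Step 10**
Reactants: 15 (2Z)-3-(2,2-dimethyl-1,3-benzodioxol-5-yl)-2-(3-iodophenoxy)prop-2-enoic acid; 10 tert-butyl (2R)-2-(acryloyloxy)-3-(2,2-dimethyl-1,3-benzodioxol-5-yl)propanoate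
Product: 16 (2Z)-2-{3-[(1E)-3-{[(2R)-1-tert-butoxy-3-(2,2-dimethyl-1,3-benzodioxol-5-yl)-1-oxopropan-2-yl]oxy}-3-oxoprop-1-en-1-yl]phenoxy}-3-(2,2-dimethyl-1,3-benzodioxol-5-yl)prop-2-enoic acid
Conditions: Pd(OAc)2 (5 mol%), Bu4NCl (1 equiv), NaHCO3 (3 equiv), DMF, 60 °C, dark; acidic work-up (pH 3)
Reagents that add atoms: none
Why: In this ligand-free Mizoroki–Heck reaction, oxidative addition of the aryl iodide to zerovalent palladium, syn insertion of the acrylate and syn β-hydride elimination should give the E cinnamate, while the free acid rides through as its carboxylate and bicarbonate is too weak to epimerise the α-acyloxy ester.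

**Step 11**
Reactants: 16 the (Z)-α-aryloxyacrylic acid of step 10
Product: 17 tert-butyl (2R)-3-(2,2-dimethyl-1,3-benzodioxol-5-yl)-2-{[(2E)-3-{(3Z)-3-[(2,2-dimethyl-1,3-benzodioxol-5-yl)methylidene]-2-oxo-2,3-dihydro-1,4-benzodioxin-6-yl}prop-2-enoyl]oxy}propanoate
Conditions: Pd(OAc)2 (10 mol%), N-acetylglycine (30 mol%), PhI(OAc)2 (1.5 equiv), KOAc (2 equiv), t-BuOH, 80 °C, N2, dark
Reagents that add atoms: none
Why: Proposed new method: the potassium carboxylate of 16 binds divalent palladium, an amino-acid-assisted concerted metalation–deprotonation cleaves the ring A C4–H bond to give a seven-membered palladacycle (Pd–O–C(=O)–Cα–O–C3–C4), PhI(OAc)2 oxidises it to tetravalent palladium, and aryl–carboxylate reductive elimination forms the C4–O bond. The closest known reaction types are the Pd(OAc)2/PhI(OAc)2 C–H lactonisation of biaryl-2-carboxylic acids and of α,α-disubstituted arylacetic acids, and the carboxylate-directed ortho C–H olefination of α-phenoxyacetic acids, which runs through the same seven-membered palladacycle. The one new ring, the six-membered 1,4-benzodioxin-2-one, is closed by C–O reductive elimination with contraction of the palladacycle, the carboxylate oxygen ending on C4. No stereocentre is formed and neither alkene is engaged, so the Z enol ether, the E cinnamate and the remote R centre should pass through unchanged. The step needs C4 over C2, which sterics should secure because C2 is wedged between the ether oxygen and the cinnamate chain; ring B lies trans to the carboxylate across the Z double bond and ring C carries only a tert-butyl ester, so neither can be reached by directed palladation. The acetate-buffered, mildly oxidising conditions are chosen so that the electron-rich benzodioxole rings are not attacked without direction.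

**Step 12**
Reactants: 17 the protected lactone of step 11
Product: 18 (2R)-3-(3,4-dihydroxyphenyl)-2-{[(2E)-3-{(3Z)-3-[(3,4-dihydroxyphenyl)methylidene]-2-oxo-2,3-dihydro-1,4-benzodioxin-6-yl}prop-2-enoyl]oxy}propanoic acid
Conditions: TFA/H2O (9:1), anisole (5 equiv), 0 °C → rt; evaporation
Reagents that add atoms: none
Why: Acidolysis removes the tert-butyl ester as its cation (trapped by water and anisole) and hydrolyses both catechol ketals, while the aryl lactone, the electron-poor enol ether and the cinnamate ester should withstand aqueous acid at room temperature.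

**Step 13**
Reactants: 18 the deprotected lactone of step 12
Product: 19 Salvianolic acid H, (2R)-2-{[(2E)-3-{3-[(Z)-1-carboxy-2-(3,4-dihydroxyphenyl)ethenoxy]-4-hydroxyphenyl}prop-2-enoyl]oxy}-3-(3,4-dihydroxyphenyl)propanoic acid
Conditions: NaHCO3 (5 equiv), degassed THF/H2O (1:1), Ar, rt; 1 M HCl to pH 2 at 0 °C; reverse-phase chromatography
Reagents that add atoms: water, O
Why: In this chemoselective ester hydrolysis the lactone is an aryl ester with a phenoxide leaving group and should open under bicarbonate, whereas the secondary alkyl cinnamate, shielded by the neighbouring carboxylate, should not; exclusion of air protects the catechols and cold acidification returns the acid without relactonisation or epimerisation.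

**Compound list**

1 | 2,2-dimethyl-1,3-benzodioxole | CC1(C)Oc2ccccc2O1 | starting material
2 | 5-bromo-2,2-dimethyl-1,3-benzodioxole | CC1(C)Oc2ccc(Br)cc2O1 | intermediate
3 | (2,2-dimethyl-1,3-benzodioxol-5-yl)lithium | [Li]c1ccc2OC(C)(C)Oc2c1 | intermediate (not isolated)
4 | 2,2-dimethyl-1,3-benzodioxole-5-carbaldehyde | O=Cc1ccc2OC(C)(C)Oc2c1 | intermediate
5 | (R)-danshensu, (2R)-3-(3,4-dihydroxyphenyl)-2-hydroxypropanoic acid | O[C@H](Cc1ccc(O)c(O)c1)C(=O)O | starting material
6 | (5R)-5-[(2,2-dimethyl-1,3-benzodioxol-5-yl)methyl]-2,2-dimethyl-1,3-dioxolan-4-one | CC1(C)O[C@H](Cc2ccc3OC(C)(C)Oc3c2)C(=O)O1 | intermediate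
7 | (2R)-3-(2,2-dimethyl-1,3-benzodioxol-5-yl)-2-hydroxypropanoic acid | O[C@H](Cc1ccc2OC(C)(C)Oc2c1)C(=O)O | intermediate
8 | tert-butyl (2R)-3-(2,2-dimethyl-1,3-benzodioxol-5-yl)-2-hydroxypropanoate | O[C@H](Cc1ccc2OC(C)(C)Oc2c1)C(=O)OC(C)(C)C | intermediate
9 | acryloyl chloride | C=CC(=O)Cl | starting material
10 | tert-butyl (2R)-2-(acryloyloxy)-3-(2,2-dimethyl-1,3-benzodioxol-5-yl)propanoate | C=CC(=O)O[C@H](Cc1ccc2OC(C)(C)Oc2c1)C(=O)OC(C)(C)C | intermediate
11 | 3-iodophenol | Oc1cccc(I)c1 | starting material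
12 | ethyl 2-diazo-2-(diethoxyphosphoryl)acetate | CCOC(=O)C(=[N+]=[N-])P(=O)(OCC)OCC | starting material
13 | ethyl 2-(diethoxyphosphoryl)-2-(3-iodophenoxy)acetate (racemic) | CCOC(=O)C(Oc1cccc(I)c1)P(=O)(OCC)OCC | intermediate
14 | ethyl (2Z)-3-(2,2-dimethyl-1,3-benzodioxol-5-yl)-2-(3-iodophenoxy)prop-2-enoate | CCOC(=O)/C(Oc1cccc(I)c1)=C/c1ccc2OC(C)(C)Oc2c1 | intermediate
15 | (2Z)-3-(2,2-dimethyl-1,3-benzodioxol-5-yl)-2-(3-iodophenoxy)prop-2-enoic acid | OC(=O)/C(Oc1cccc(I)c1)=C/c1ccc2OC(C)(C)Oc2c1 | intermediate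
16 | (2Z)-2-{3-[(1E)-3-{[(2R)-1-tert-butoxy-3-(2,2-dimethyl-1,3-benzodioxol-5-yl)-1-oxopropan-2-yl]oxy}-3-oxoprop-1-en-1-yl]phenoxy}-3-(2,2-dimethyl-1,3-benzodioxol-5-yl)prop-2-enoic acid | O=C(/C=C/c1cccc(O/C(=C\c2ccc3OC(C)(C)Oc3c2)C(=O)O)c1)O[C@H](Cc1ccc2OC(C)(C)Oc2c1)C(=O)OC(C)(C)C | intermediate
17 | tert-butyl (2R)-3-(2,2-dimethyl-1,3-benzodioxol-5-yl)-2-{[(2E)-3-{(3Z)-3-[(2,2-dimethyl-1,3-benzodioxol-5-yl)methylidene]-2-oxo-2,3-dihydro-1,4-benzodioxin-6-yl}prop-2-enoyl]oxy}propanoate | O=C(/C=C/c1ccc2OC(=O)/C(=C/c3ccc4OC(C)(C)Oc4c3)Oc2c1)O[C@H](Cc1ccc2OC(C)(C)Oc2c1)C(=O)OC(C)(C)C | intermediate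
18 | (2R)-3-(3,4-dihydroxyphenyl)-2-{[(2E)-3-{(3Z)-3-[(3,4-dihydroxyphenyl)methylidene]-2-oxo-2,3-dihydro-1,4-benzodioxin-6-yl}prop-2-enoyl]oxy}propanoic acid | O=C(/C=C/c1ccc2OC(=O)/C(=C/c3ccc(O)c(O)c3)Oc2c1)O[C@H](Cc1ccc(O)c(O)c1)C(=O)O | intermediate
19 | Salvianolic acid H | O=C(/C=C/c1ccc(O)c(O/C(=C\c2ccc(O)c(O)c2)C(=O)O)c1)O[C@H](Cc1ccc(O)c(O)c1)C(=O)O | target

**Total step count:** 13.
**Longest linear sequence:** 8 steps (steps 3, 4, 5, 6, 10, 11, 12, 13 from 5; the line from 1 through steps 1, 2, 8, 9, 10, 11, 12, 13 is equally long).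

**Steps most likely to fail**

Step 11. Palladation may not reach C4: it may instead occur at the vinylic C–H cis to the carboxylate or at C2, or the oxidant may degrade the electron-rich rings before the lactone closes. The fallback uses known chemistry and brings the C4 oxygen in from the start; it sets out from alcohol 8 and aldehyde 4 and rejoins the route at target 19.
- 3,4-Dihydroxybenzaldehyde is alkylated at its more acidic 4-hydroxyl (MOMCl, K2CO3, acetone) to give 3-hydroxy-4-(methoxymethoxy)benzaldehyde F1.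
- Alcohol 8 opens Meldrum's acid (toluene, 90 °C) to give 3-{[(2R)-1-tert-butoxy-3-(2,2-dimethyl-1,3-benzodioxol-5-yl)-1-oxopropan-2-yl]oxy}-3-oxopropanoic acid F2.
- Knoevenagel–Doebner condensation of F1 with F2 (pyridine, cat. piperidine, 60 °C) gives tert-butyl (2R)-3-(2,2-dimethyl-1,3-benzodioxol-5-yl)-2-({(2E)-3-[3-hydroxy-4-(methoxymethoxy)phenyl]prop-2-enoyl}oxy)propanoate F3.
- Regitz diazo transfer to tert-butyl diethylphosphonoacetate (4-acetamidobenzenesulfonyl azide, DBU, MeCN) gives tert-butyl 2-diazo-2-(diethoxyphosphoryl)acetate F4.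
- Rh2(OAc)4-catalysed O–H insertion of F4 into the phenol of F3 gives the α-aryloxy phosphonoacetate F5.
- Horner–Wadsworth–Emmons olefination of F5 with aldehyde 4 (LiCl, DBU, MeCN) gives the fully protected (Z)-enol ether di-tert-butyl ester F6.
- TFA/H2O then removes both tert-butyl esters, both acetonides and the methoxymethyl ether in one operation to give 19.

Step 3. Ketalisation of the catechol may stay incomplete on the sparingly soluble free acid, with methyl ester formation competing. The fallback sets out from 5 and returns at 7. Fischer esterification (MeOH, SOCl2, 0 °C → rt) gives methyl (2R)-3-(3,4-dihydroxyphenyl)-2-hydroxypropanoate F7. Ketalisation of the now soluble ester (2,2-dimethoxypropane, cat. TsOH, benzene, reflux with MeOH removal) gives methyl (2R)-3-(2,2-dimethyl-1,3-benzodioxol-5-yl)-2-hydroxypropanoate F8, and LiOH in THF/H2O at 0 °C gives acid 7.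

Step 8. Geometric control in the olefination may be poor, or deprotonation of the α-aryloxy phosphonate sluggish. The fallback sets out from 11 and 4 and returns at 15. O-alkylation of 3-iodophenol 11 with chloroacetic acid (aq. NaOH, reflux) gives (3-iodophenoxy)acetic acid F9. A Perkin condensation of F9 with aldehyde 4 (Ac2O, Et3N, 110 °C, then aqueous hydrolysis of the mixed anhydride) gives acid 15 directly, under equilibrating conditions that should favour the carboxyl trans to ring B.

**Further compounds**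

F1 | step 11 | 3-hydroxy-4-(methoxymethoxy)benzaldehyde | O=Cc1ccc(OCOC)c(O)c1
F2 | step 11 | 3-{[(2R)-1-tert-butoxy-3-(2,2-dimethyl-1,3-benzodioxol-5-yl)-1-oxopropan-2-yl]oxy}-3-oxopropanoic acid | OC(=O)CC(=O)O[C@H](Cc1ccc2OC(C)(C)Oc2c1)C(=O)OC(C)(C)C
F3 | step 11 | tert-butyl (2R)-3-(2,2-dimethyl-1,3-benzodioxol-5-yl)-2-({(2E)-3-[3-hydroxy-4-(methoxymethoxy)phenyl]prop-2-enoyl}oxy)propanoate | O=C(/C=C/c1ccc(OCOC)c(O)c1)O[C@H](Cc1ccc2OC(C)(C)Oc2c1)C(=O)OC(C)(C)C
F4 | step 11 | tert-butyl 2-diazo-2-(diethoxyphosphoryl)acetate | CCOP(=O)(OCC)C(=[N+]=[N-])C(=O)OC(C)(C)C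
F5 | step 11 | tert-butyl (2R)-2-{[(2E)-3-{3-[2-tert-butoxy-1-(diethoxyphosphoryl)-2-oxoethoxy]-4-(methoxymethoxy)phenyl}prop-2-enoyl]oxy}-3-(2,2-dimethyl-1,3-benzodioxol-5-yl)propanoate | O=C(/C=C/c1ccc(OCOC)c(OC(C(=O)OC(C)(C)C)P(=O)(OCC)OCC)c1)O[C@H](Cc1ccc2OC(C)(C)Oc2c1)C(=O)OC(C)(C)C
F6 | step 11 | tert-butyl (2Z)-2-{5-[(1E)-3-{[(2R)-1-tert-butoxy-3-(2,2-dimethyl-1,3-benzodioxol-5-yl)-1-oxopropan-2-yl]oxy}-3-oxoprop-1-en-1-yl]-2-(methoxymethoxy)phenoxy}-3-(2,2-dimethyl-1,3-benzodioxol-5-yl)prop-2-enoate | O=C(/C=C/c1ccc(OCOC)c(O/C(=C\c2ccc3OC(C)(C)Oc3c2)C(=O)OC(C)(C)C)c1)O[C@H](Cc1ccc2OC(C)(C)Oc2c1)C(=O)OC(C)(C)C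
F7 | step 3 | methyl (2R)-3-(3,4-dihydroxyphenyl)-2-hydroxypropanoate | O[C@H](Cc1ccc(O)c(O)c1)C(=O)OC
F8 | step 3 | methyl (2R)-3-(2,2-dimethyl-1,3-benzodioxol-5-yl)-2-hydroxypropanoate | O[C@H](Cc1ccc2OC(C)(C)Oc2c1)C(=O)OC
F9 | step 8 | (3-iodophenoxy)acetic acid | OC(=O)COc1cccc(I)c1
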